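(All runs were generated by integration with made-up constants; noise was put on by code.)

- Start from amounts: of the free monomer charged, one share sits in chains, the rest doesn't. The readings give that share over time. Both runs share this flask's feed and [initiator], and differ from it in the charge.

| setting | summer | dawn | flask |
|---|---|---|---|
| free monomer | 0.17 M (fed, over 4.0 s) | 0.66 M (fed, over 4.0 s) | 0.33 M (fed, over 4.0 s) |
| initiator | 12 mM | 12 mM | 12 mM |
| remark | run made earlier; the fed solution adds 0.20 times the starting volume | run made earlier; the fed solution adds 0.20 times the starting volume | the fed solution adds 0.20 times the starting volume |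
| time |  |  | 5.0 min |

- summer (time / min: monomer in chains / %): 1.33: 32.8; 2.00: 44.1; 3.00: 53.6; 4.00: 62.2; 6.00: 67.9
- dawn (time / min: monomer in chains / %): 1.33: 41.1; 2.00: 51.9; 3.00: 61.0; 4.00: 67.8; 6.00: 72.9

(readings scatter by 1 percentage point)

* time, not beyond 5.0 min, at which the flask holds most monomer in chains
* the amount of monomer in chains, in percent of the free monomer charged, at that time

- Fix the time first: no proposed step removes monomer in chains, and both runs rise at each reading, so take 5.0 min.
- Replace each curve by its mean pace, the constant it would have if the uptake were pseudo-first-order: the natural log of charged over unconverted share, divided by the time.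
- Average the paces read either side of 5.0 min: the summer run gives 0.216 min⁻¹, the dawn run 0.250 min⁻¹.
- Take the flask's mean pace, the steady constant that gives its share at 5.0 min, midway between them: 0.233 min⁻¹. That means 68.9%.
- Object: the pace falls with time, so averaging may mislead. Test it across twice the gap, predicting 4.00 min from 2.00 min and 6.00 min. The share misses by 0.47 percentage points in the summer run and 1.1 points in the dawn run, near the scatter of 1 point. Keep it.
- Object again: midway assumes a log scale of charge. A straight line in charge gives 67.9%. Two charges can't choose, so commit to 68.9% and carry that gap of 1.00 point as the margin.
- The forecast says 68.5% at 5 min, slightly below my figure, and also holds that “0.33 M lies almost exactly midway between the two runs on a log scale”.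
- The flask gives 68.8% at 5.00 min.

    free monomer + initiator → living end + monomer in chains (k = 0.230 M⁻¹ s⁻¹)
    free monomer ⇌ dormant form (K = 2.00, k = 0.00480 s⁻¹)
    free monomer + living end → monomer in chains + living end, rate k3*[living end]*[free monomer] (k = 0.920 M⁻¹ s⁻¹)

- The flask's result means a mean pace of 0.233 min⁻¹ against the reckoned 0.233 min⁻¹. At 5.00 min the flask still holds 6.17% as free monomer and 25.0% as dormant form, and by 50.0 min it has 99.4% in chains. Now read the same flask at 2.0 min: the two runs' paces at that time average 0.328 min⁻¹, faster than 0.233 min⁻¹, which gives 48.1%, and that neighbouring flask holds 49.0% in chains.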